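## Structural features

The target, compound 15, is a depside: two benzene rings joined through one aryl ester and carrying no stereocentre. Ring A is a 2,4-dihydroxy-6-(2-oxoheptyl)benzoyl group; ring B is the same resorcylate unit with a free carboxylic acid, acylated on the oxygen para to that carboxyl, so the molecule is a dimer of one C14 unit. Since nothing stereochemical has to be set, every problem is one of regiochemistry and chemoselectivity among three phenols, one acid, two ketones and one ester. The fragile points are the aryl ester (alcoholysis, aminolysis, hydroxide), the two aryl-CH2 ketones (each enolizable and ortho to a ring carbonyl on which its enol can close to an isocoumarin) and the salicylic acid of ring B. The real difficulty is the ester bond itself: its acyl carbon sits between two ortho substituents of an electron-rich ring, and its partner is a weakly nucleophilic phenol. The key step exploits the fact that the ester carbon, the six carbons of ring A and the seven side-chain carbons form one unbranched C14 chain oxygenated at C1, C3, C5, C7 and C9. A bond from chain C2 to chain C7 (ring A C1 to C6) folds that chain into the benzene ring after the ester has been made. Ring B shows the same pattern, so a single chain precursor can serve both rings.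

## Logic of the disconnections

15 back to 14 and 13. The benzyl C–O bond of the ring B carboxyl is restored first, then the four C–O bonds of the two dioxolanes on the side-chain ketones. Nothing is gained in skeleton, but the only acidic step then meets the molecule while the carboxyl is still an ester, and the last step is a neutral hydrogenolysis. The demand is that dilute acid spares two esters and that hydrogenolysis spares two ketones that are not conjugated with the rings.

13 back to 11, through 12. The ring A bond between the carbon bearing the ester and the carbon bearing the side chain is cut, together with the aromatic unsaturation. Ring A becomes an open 3,5,7-triketo chain hanging from the depside oxygen. The gain is that the hindered ester no longer has to be made on a finished di-ortho-substituted benzoic acid. The demand is an aldol of chain C2 on C7 that outruns every process that would expel the ring B phenoxide from 11.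

11 back to 9 and 6, through 10. The acyl C–O bond of the depside is cut. The acyl part becomes 10, released from 6 by a retro-hetero-Diels–Alder fragmentation, and the oxygen part is 9. The 2-hydroxyl of 9 stays free, because its hydrogen bond to the ester carbonyl should keep it from reacting; this saves a benzyl ether and the steps needed to place it. The demand is that the hydroxyl para to the ester captures the ketene faster than the ketene closes on its own enol oxygen.

9 back to 8, and 8 back to 6 through 7. In 9 the acyl C–O bond of the benzyl ester is cut and the carboxyl and the ortho oxygen are tied back into an acetonide. In 8 the same ring bond as in ring A is cut, this time with the carboxyl carbon locked in the dioxinone of 6. Ring B therefore comes from the intermediate that also feeds ring A, with no separate aromatic starting material, no lateral acylation and no late ketalization next to an ester. The demand is a base-only sequence (amine for the fold, alkoxide for the ring opening) so that the dioxolane survives.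

6 back to 5 and 3. The bond between chain C6 and C7 is cut, a Claisen-type disconnection of the β-diketone. It divides the C14 chain into a C6 dioxinone piece and a C8 acyl donor that already carries the masked ketone. The demand is clean acylation of the dianion of 5 at its terminal carbon by an enolizable amide.

5 back to 4, and 3 back to 2 and 1. In 5 the bond between the side-chain CH2 and the acetyl carbonyl is cut, leaving the dienolate of 4 and an acetyl donor. In 3 the amide C–N bond and then the ketal C–O bonds are cut, leaving 1. Both branches end in commercial materials and rely on standard carbonyl chemistry.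

## Other disconnections considered

Alternative 1: The cut removes both ortho carbon substituents of a resorcinol ring at once, the ring-to-carboxyl bond and the ring-to-CH2 bond. In the forward sense, the aryne 3,5-bis(methoxymethoxy)benzyne A1, generated with CsF, would insert into a C–C bond of dibenzyl malonate A2. The malonate carbanion adds to the aryne carbon remote from the flanking oxygen, the aryl anion closes on an ester carbonyl, and the four-membered alkoxide opens to dibenzyl 3,5-bis(methoxymethoxy)homophthalate A3.
- In its favour: the neighbouring oxygen directs the regiochemistry, two C–C bonds form in one operation on a ring that is already aromatic, and the aliphatic and aromatic esters of A3 differ in reactivity.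
- Against it here: A3 carries a carboxymethyl group where a 2-oxoheptyl group is needed, so each ring needs an ester-to-ketone conversion and a ketalization. The phenols of ring B must be told apart after acetal removal, the acetals come off only under acid, and the depside bond would still be made by activating a di-ortho-substituted acid.
- Comparison: on regiocontrol of the ring substitution it is the equal of the chosen plan. On the ring-forming mechanism it is the better, since it has no competing fold and no tautomer mixtures. On step economy and on the ester-forming event the chosen plan is better, because 6 supplies both rings and the ester exists before ring A does.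

Alternative 2: The cut takes the ring A aryl-to-carbonyl bond and the carbonyl-to-oxygen bond together, so the ester carbon comes from carbon monoxide A6. Forward, 2-{[3,5-bis(benzyloxy)-2-iodophenyl]methyl}-2-pentyl-1,3-dioxolane A4, A6 and benzyl 2-(benzyloxy)-4-hydroxy-6-[(2-pentyl-1,3-dioxolan-2-yl)methyl]benzoate A5 would combine under Pd(OAc)2, Xantphos and Et3N, the divalent palladium salt being reduced in the flask to zerovalent palladium. Oxidative addition, insertion of A6 and attack of the phenoxide on the aroylpalladium would give the fully protected depside A7.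
- In its favour: no hindered benzoic acid is ever activated, which makes it the equal of the chosen plan on that point. A5 has a single free hydroxyl, so the site of acylation is certain, which is better than relying on a hydrogen bond in step 6. There are no polycarbonyl tautomers and no lactonization competitor, so the bond-forming event is more predictable.
- Against it here: oxidative addition at an iodide flanked by two ortho groups on an electron-rich ring is slow, the aroylpalladium is hindered and the phenoxide is a poor nucleophile, so reduction of the iodide can compete. A4 and A5 need separate sequences (regioselective iodination, phenol differentiation), and three benzyl ethers are carried.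
- Comparison: the end game is equal (acid, then hydrogenolysis). The step count is higher than in the chosen plan because the two rings share no advanced intermediate.

Alternative 3: The cut takes two ring bonds of a resorcylate ring (C1–C2 and C5–C6), so the ring comes from a four-carbon diene and a two-carbon alkyne. Forward, 1,1-dimethoxy-3-(trimethylsilyloxy)buta-1,3-diene A8 and benzyl 4-(2-pentyl-1,3-dioxolan-2-yl)but-2-ynoate A9 would undergo a Diels–Alder reaction in which the nucleophilic CH2 terminus of A8 bonds to the β-carbon of A9. The adduct aromatizes by loss of one methoxy group and the silyl group to give benzyl 4-hydroxy-2-methoxy-6-[(2-pentyl-1,3-dioxolan-2-yl)methyl]benzoate A10.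
- In its favour: the polarization of both partners fixes the regiochemistry, and a cycloaddition has no alternative fold, which is better than the aldol. A10 arrives with the 4-hydroxyl free and the 2-oxygen capped, exactly the differentiation ring B needs, which is also better than the chosen plan.
- Against it here: the 2-O-methyl group must later be cleaved on both rings with a boron trihalide in the presence of ketals, a benzyl ester and the depside. A9 is a propargylic ynoate that can isomerize to an allene, and β-alkyl ynoates are sluggish dienophiles. The depside bond again needs activation of a hindered acid.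
- Comparison: ring construction is equal or better; overall step count and the ester-forming event are worse than in the chosen plan.

Key step: step 7

Assumption: the chelated 2-hydroxyl of ring B is left unprotected, on the expectation that the hydroxyl para to the ester is the one that captures the acylketene; 11 and 13 are therefore the benzyl-ester, free-phenol forms of the precursor and product of the key step.

## Route

Step 1
Reactants: 1 ethyl 3-oxooctanoate
Product: 2 ethyl 2-(2-pentyl-1,3-dioxolan-2-yl)acetate
Conditions: HOCH2CH2OH (3 equiv), p-TsOH·H2O (cat.), PhMe, reflux, Dean–Stark trap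
Reagents that add atoms: ethylene glycol, OCCO
Why: Acid-catalysed ketalization driven by azeotropic removal of water; the ketone of the β-keto ester is the only carbonyl that can form a dioxolane and the ester is untouched.

Step 2
Reactants: 2 ethyl 2-(2-pentyl-1,3-dioxolan-2-yl)acetate
Product: 3 N-methoxy-N-methyl-2-(2-pentyl-1,3-dioxolan-2-yl)acetamide
Conditions: MeNH(OMe)·HCl (1.5 equiv), i-PrMgCl (3.0 equiv), THF, −20 → 0 °C
Reagents that add atoms: N,O-dimethylhydroxylamine hydrochloride, CNOC.Cl
Why: Aminolysis of the ester by the chloromagnesium amide formed from the amine salt and i-PrMgCl (N-methoxy-N-methylamide synthesis); the ketal is inert to the basic medium and the amide does not react further.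

Step 3
Reactants: 4 2,2,6-trimethyl-4H-1,3-dioxin-4-one
Product: 5 2,2-dimethyl-6-(2-oxopropyl)-4H-1,3-dioxin-4-one
Conditions: 4 (2 equiv), LiN(SiMe3)2 (2 equiv), THF, −78 °C; AcCl (1 equiv), −78 → −20 °C; aq. NH4Cl
Reagents that add atoms: acetyl chloride, CC(=O)Cl
Why: γ-Deprotonation gives the lithium dienolate of 4, which is C-acylated at the exocyclic carbon (vinylogous Claisen-type acylation); the enolate is used in twofold excess because 5 is more acidic than 4.

Step 4
Reactants: 5 2,2-dimethyl-6-(2-oxopropyl)-4H-1,3-dioxin-4-one; 3 N-methoxy-N-methyl-2-(2-pentyl-1,3-dioxolan-2-yl)acetamide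
Product: 6 2,2-dimethyl-6-[2,4-dioxo-5-(2-pentyl-1,3-dioxolan-2-yl)pentyl]-4H-1,3-dioxin-4-one
Conditions: LiN(i-Pr)2 (2.1 equiv), THF, −78 °C; then 3, −78 → −40 °C; AcOH quench at −78 °C
Reagents that add atoms: none
Why: Double deprotonation of 5 gives a dianion that reacts at its terminal carbon; Claisen-type acylation by the N-methoxy-N-methylamide stops at the chelated tetrahedral adduct, so the β-diketone appears only on quenching and cannot consume the base.

Step 5
Reactants: 6 2,2-dimethyl-6-[2,4-dioxo-5-(2-pentyl-1,3-dioxolan-2-yl)pentyl]-4H-1,3-dioxin-4-one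
Product: 9 benzyl 2,4-dihydroxy-6-[(2-pentyl-1,3-dioxolan-2-yl)methyl]benzoate, via dioxinone aldol adduct 7 (not isolated), via benzodioxinone 8 (not isolated)
Conditions: Et3N (3 equiv), CH2Cl2, rt; evaporate from PhMe; BnOH (10 equiv), Cs2CO3 (2 equiv), THF, 60 °C; AcOH to about pH 5
Reagents that add atoms: benzyl alcohol, OCc1ccccc1
Why: Triethylamine folds 6 by the 6-(enolendo)-exo-trig aldol of the dioxinone α-carbon (chain C2) on the C7 ketone, and dehydration of 7 with enolization gives the resorcylate acetonide 8 (aldol aromatization of a diketo-dioxinone). Benzyl alkoxide formed with Cs2CO3 then adds to the acylal carbonyl of 8 and the heterocycle opens with loss of acetone (base-mediated alcoholysis of a salicylate acetonide), leaving the benzyl ester with both phenols free. Nothing more acidic than acetic acid is used, so the dioxolane is kept.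

Step 6
Reactants: 6 2,2-dimethyl-6-[2,4-dioxo-5-(2-pentyl-1,3-dioxolan-2-yl)pentyl]-4H-1,3-dioxin-4-one; 9 benzyl 2,4-dihydroxy-6-[(2-pentyl-1,3-dioxolan-2-yl)methyl]benzoate
Product: 11 benzyl 2-hydroxy-6-[(2-pentyl-1,3-dioxolan-2-yl)methyl]-4-{[3,5,7-trioxo-8-(2-pentyl-1,3-dioxolan-2-yl)octanoyl]oxy}benzoate, via acylketene 10 (not isolated)
Conditions: 9 (1.5 equiv, about 0.5 M), PhMe, 110 °C, 6 added in portions; evaporate and use crude (surplus 9 recovered after step 7)
Reagents that add atoms: none
Why: Thermal retro-hetero-Diels–Alder loss of acetone from 6 releases acylketene 10, and the unchelated hydroxyl of 9 para to the ester adds to it (acylketene capture by a phenol), the 2-hydroxyl being held in a hydrogen bond to the ester carbonyl. A concentrated excess of the phenol keeps bimolecular capture ahead of closure of the ketene on its own enol oxygen.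

Step 7
Reactants: 11 benzyl 2-hydroxy-6-[(2-pentyl-1,3-dioxolan-2-yl)methyl]-4-{[3,5,7-trioxo-8-(2-pentyl-1,3-dioxolan-2-yl)octanoyl]oxy}benzoate
Product: 13 benzyl 4-({2,4-dihydroxy-6-[(2-pentyl-1,3-dioxolan-2-yl)methyl]benzoyl}oxy)-2-hydroxy-6-[(2-pentyl-1,3-dioxolan-2-yl)methyl]benzoate, via aryl aldol adduct 12 (not isolated)
Conditions: Et3N (3 equiv), 4 Å molecular sieves, CH2Cl2, 0 °C → rt; pH 5 phosphate buffer wash
Reagents that add atoms: none
Why: Triethylamine reversibly ionizes the 1,3-dicarbonyl units of 11, and the carbanion at chain C2, flanked by the aryl ester carbonyl and the C3 ketone, adds to the C7 ketone to give the six-membered adduct 12, which loses water by E1cB elimination and enolizes at C3 and C5 to the benzene ring of 13. The closest known reaction type is the amine- or carbonate-induced aldol aromatization of dioxinone-derived 3,5,7-triketo esters to resorcylates. Ring A closes in the 6-(enolendo)-exo-trig mode, with the C2–C3 enolate inside the new ring and the C7 carbonyl oxygen outside it. No stereocentre results: the two sp3 centres of 12 form without control and both become aromatic carbons. Three selectivities are needed: aldol at C7 rather than Claisen attack of C6 on the ester carbon; aldol rather than lactonization of the C5 enol oxygen onto the ester carbon, which would give a 4-hydroxy-2-pyranone and release 9; and survival of the aryl ester toward intermolecular acyl transfer. The first two rest on the ketone being the better electrophile and on the attacking C1–C2–C3 enolate deactivating the ester carbonyl it is conjugated with; the third rests on a tertiary amine in an aprotic solvent with no alcohol present. The dioxolane removes C9 as an electrophile, so no C4-to-C9 aldol can occur, and its quaternary carbon shields C8 from acting as a nucleophile toward C3. The sieves take up the water released, so the new depside is not exposed to wet base.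

Step 8
Reactants: 13 benzyl 4-({2,4-dihydroxy-6-[(2-pentyl-1,3-dioxolan-2-yl)methyl]benzoyl}oxy)-2-hydroxy-6-[(2-pentyl-1,3-dioxolan-2-yl)methyl]benzoate
Product: 14 benzyl 4-{[2,4-dihydroxy-6-(2-oxoheptyl)benzoyl]oxy}-2-hydroxy-6-(2-oxoheptyl)benzoate
Conditions: 1 M aq. HCl/THF (1:4), 0 °C → rt
Reagents that add atoms: water, O
Why: Acid-catalysed hydrolysis of two dialkyl-ketone dioxolanes; the benzyl ester and the hindered, hydrogen-bonded aryl ester should tolerate dilute aqueous acid at room temperature, and keeping the carboxyl esterified avoids lactol and isocoumarin chemistry on ring B.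

Step 9
Reactants: 14 benzyl 4-{[2,4-dihydroxy-6-(2-oxoheptyl)benzoyl]oxy}-2-hydroxy-6-(2-oxoheptyl)benzoate
Product: 15 4-{[2,4-dihydroxy-6-(2-oxoheptyl)benzoyl]oxy}-2-hydroxy-6-(2-oxoheptyl)benzoic acid
Conditions: H2 (1 atm), 10% Pd/C, EtOAc, rt
Reagents that add atoms: none
Why: Hydrogenolysis of the benzyl ester under neutral conditions; the ketones are not conjugated with the rings and carry no benzylic C–O bond, and the aryl ester and phenols are inert.

## Compound list

1 | ethyl 3-oxooctanoate | CCCCCC(=O)CC(=O)OCC | starting material
2 | ethyl 2-(2-pentyl-1,3-dioxolan-2-yl)acetate | CCCCCC1(CC(=O)OCC)OCCO1 | intermediate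
3 | N-methoxy-N-methyl-2-(2-pentyl-1,3-dioxolan-2-yl)acetamide | CCCCCC1(CC(=O)N(C)OC)OCCO1 | intermediate
4 | 2,2,6-trimethyl-4H-1,3-dioxin-4-one | CC1=CC(=O)OC(C)(C)O1 | starting material
5 | 2,2-dimethyl-6-(2-oxopropyl)-4H-1,3-dioxin-4-one | CC(=O)CC1=CC(=O)OC(C)(C)O1 | intermediate
6 | 2,2-dimethyl-6-[2,4-dioxo-5-(2-pentyl-1,3-dioxolan-2-yl)pentyl]-4H-1,3-dioxin-4-one | CCCCCC1(CC(=O)CC(=O)CC2=CC(=O)OC(C)(C)O2)OCCO1 | intermediate
7 | 5-hydroxy-2,2-dimethyl-5-[(2-pentyl-1,3-dioxolan-2-yl)methyl]-5,6-dihydro-4H-1,3-benzodioxine-4,7(8H)-dione (dioxinone aldol adduct; racemic, centre lost on aromatization; not isolated) | CCCCCC1(CC2(O)CC(=O)CC3=C2C(=O)OC(C)(C)O3)OCCO1 | intermediate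
8 | 7-hydroxy-2,2-dimethyl-5-[(2-pentyl-1,3-dioxolan-2-yl)methyl]-4H-1,3-benzodioxin-4-one (benzodioxinone; not isolated in step 5) | CCCCCC1(Cc2cc(O)cc3OC(C)(C)OC(=O)c23)OCCO1 | intermediate
9 | benzyl 2,4-dihydroxy-6-[(2-pentyl-1,3-dioxolan-2-yl)methyl]benzoate | CCCCCC1(Cc2cc(O)cc(O)c2C(=O)OCc2ccccc2)OCCO1 | intermediate
10 | 8-(2-pentyl-1,3-dioxolan-2-yl)oct-1-ene-1,3,5,7-tetrone (acylketene; not isolated) | CCCCCC1(CC(=O)CC(=O)CC(=O)C=C=O)OCCO1 | intermediate
11 | benzyl 2-hydroxy-6-[(2-pentyl-1,3-dioxolan-2-yl)methyl]-4-{[3,5,7-trioxo-8-(2-pentyl-1,3-dioxolan-2-yl)octanoyl]oxy}benzoate (ring B aryl ester of 9,9-(ethylenedioxy)-3,5,7-trioxotetradecanoic acid) | CCCCCC1(CC(=O)CC(=O)CC(=O)CC(=O)Oc2cc(O)c(C(=O)OCc3ccccc3)c(CC3(CCCCC)OCCO3)c2)OCCO1 | intermediate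
12 | benzyl 2-hydroxy-4-({2-hydroxy-4,6-dioxo-2-[(2-pentyl-1,3-dioxolan-2-yl)methyl]cyclohexane-1-carbonyl}oxy)-6-[(2-pentyl-1,3-dioxolan-2-yl)methyl]benzoate (aryl aldol adduct; stereoisomer mixture, both centres lost on aromatization; not isolated) | CCCCCC1(CC2(O)CC(=O)CC(=O)C2C(=O)Oc2cc(O)c(C(=O)OCc3ccccc3)c(CC3(CCCCC)OCCO3)c2)OCCO1 | intermediate
13 | benzyl 4-({2,4-dihydroxy-6-[(2-pentyl-1,3-dioxolan-2-yl)methyl]benzoyl}oxy)-2-hydroxy-6-[(2-pentyl-1,3-dioxolan-2-yl)methyl]benzoate | CCCCCC1(Cc2cc(O)cc(O)c2C(=O)Oc2cc(O)c(C(=O)OCc3ccccc3)c(CC3(CCCCC)OCCO3)c2)OCCO1 | intermediate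
14 | benzyl 4-{[2,4-dihydroxy-6-(2-oxoheptyl)benzoyl]oxy}-2-hydroxy-6-(2-oxoheptyl)benzoate | CCCCCC(=O)Cc1cc(O)cc(O)c1C(=O)Oc1cc(O)c(C(=O)OCc2ccccc2)c(CC(=O)CCCCC)c1 | intermediate
15 | 4-{[2,4-dihydroxy-6-(2-oxoheptyl)benzoyl]oxy}-2-hydroxy-6-(2-oxoheptyl)benzoic acid | CCCCCC(=O)Cc1cc(OC(=O)c2c(O)cc(O)cc2CC(=O)CCCCC)cc(O)c1C(=O)O | target

## Step count and least certain steps

Total: 9 steps. Longest linear sequence: 8 steps (1, 2, 4, 5, 6, 7, 8, 9), with step 3 as a one-step branch; intermediate 6 is used twice, in steps 5 and 6.

Step 7 (key step). The process most likely to intrude is loss of the ring B phenoxide before the aldol. This can happen by closure of the C5 enol oxygen on the activated aryl ester carbon to give a pyranone, or by E1cB elimination from the C2 enolate to the acylketene, which then closes in the same way. An aryloxide is a far better leaving group than the alkoxides of the esters on which this aromatization is established, and a stalled dehydration of 12 would prolong the exposure to base. The fallback aromatizes first and makes the ester afterwards; it sets out from 6 and returns to the route at 15. The first stage of step 5 alone (Et3N, CH2Cl2), worked up at that point, gives 8 as an isolated compound; here the carboxyl carbon is locked in the acetonide and cannot lose an aryloxide. Benzylation (BnBr, K2CO3, DMF) gives 7-(benzyloxy)-2,2-dimethyl-5-[(2-pentyl-1,3-dioxolan-2-yl)methyl]-4H-1,3-benzodioxin-4-one F1. Irradiation at 300 nm in CH2Cl2 in the presence of 9 expels acetone and gives the quinone ketene 3-(benzyloxy)-6-(oxomethylidene)-5-[(2-pentyl-1,3-dioxolan-2-yl)methyl]cyclohexa-2,4-dien-1-one F2. This ketene has no internal nucleophile, so the 4-hydroxyl of 9 should capture it to give benzyl 4-({4-(benzyloxy)-2-hydroxy-6-[(2-pentyl-1,3-dioxolan-2-yl)methyl]benzoyl}oxy)-2-hydroxy-6-[(2-pentyl-1,3-dioxolan-2-yl)methyl]benzoate F3; the precedent is photochemical acyl transfer from such benzodioxinones to alcohols. Dilute aqueous HCl in THF then gives benzyl 4-{[4-(benzyloxy)-2-hydroxy-6-(2-oxoheptyl)benzoyl]oxy}-2-hydroxy-6-(2-oxoheptyl)benzoate F4, and hydrogenolysis over Pd/C removes both benzyl groups to give 15.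

Step 6. The acylketene may close on its own C5 enol oxygen faster than a weakly nucleophilic, ester-substituted phenol can capture it, and some acylation may occur at the chelated 2-hydroxyl. The fallback abandons ketene capture for a conventional esterification; it sets out from 9 and returns at 15. Exhaustive benzylation (BnBr, K2CO3, DMF, 60 °C) gives benzyl 2,4-bis(benzyloxy)-6-[(2-pentyl-1,3-dioxolan-2-yl)methyl]benzoate F5, and saponification (KOH, aqueous DMSO, 90 °C) gives 2,4-bis(benzyloxy)-6-[(2-pentyl-1,3-dioxolan-2-yl)methyl]benzoic acid F6. Steglich esterification (N,N'-dicyclohexylcarbodiimide, DMAP, CH2Cl2) with a second portion of 9 at its 4-hydroxyl gives benzyl 4-({2,4-bis(benzyloxy)-6-[(2-pentyl-1,3-dioxolan-2-yl)methyl]benzoyl}oxy)-2-hydroxy-6-[(2-pentyl-1,3-dioxolan-2-yl)methyl]benzoate F7. Dilute aqueous HCl in THF gives benzyl 4-{[2,4-bis(benzyloxy)-6-(2-oxoheptyl)benzoyl]oxy}-2-hydroxy-6-(2-oxoheptyl)benzoate F8, and hydrogenolysis over Pd/C gives 15.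

Step 5. The alcoholysis stage may stall, because the phenoxide formed at the 7-position under base donates into the carbonyl para to it and lowers its electrophilicity; forcing the reaction invites hydrolysis to the acid by adventitious hydroxide. The fallback replaces alkoxide opening by ketene capture; it sets out from 6 and returns at 9. Heating 6 with benzyl alcohol in toluene at 110 °C releases 10, which the alcohol should capture as benzyl 3,5,7-trioxo-8-(2-pentyl-1,3-dioxolan-2-yl)octanoate F9. Triethylamine in CH2Cl2 then folds F9 by the same C2-to-C7 aldol through benzyl 2-hydroxy-4,6-dioxo-2-[(2-pentyl-1,3-dioxolan-2-yl)methyl]cyclohexane-1-carboxylate F10, which dehydrates and enolizes to 9.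

Step 4. Proton transfer from the α-CH2 of amide 3 to the dianion may compete with acylation, quenching the nucleophile and opening the dioxolane by β-elimination. The fallback replaces the Claisen acylation by aldol addition and oxidation; it sets out from 2 and returns at 6. Reduction with i-Bu2AlH (CH2Cl2, −78 °C) takes 2 to 2-(2-pentyl-1,3-dioxolan-2-yl)acetaldehyde F11. Addition of the dianion of 5 (LiN(i-Pr)2, THF, −78 °C), which should be faster than enolization of an aldehyde, gives racemic 6-[4-hydroxy-2-oxo-5-(2-pentyl-1,3-dioxolan-2-yl)pentyl]-2,2-dimethyl-4H-1,3-dioxin-4-one F12, and Dess–Martin periodinane oxidizes F12 to 6, removing the carbinol stereocentre.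

Step 8. Hydrolysis of two ketals next to quaternary carbons may be slow, and longer acid exposure invites acid-promoted acyl transfer: closure of a freed ketone enol on the neighbouring benzyl ester with loss of the benzyl group as its alcohol. The fallback reverses the order of unmasking; it sets out from 13 and returns at 15. Hydrogenolysis (H2, Pd/C, EtOAc) first gives 4-({2,4-dihydroxy-6-[(2-pentyl-1,3-dioxolan-2-yl)methyl]benzoyl}oxy)-2-hydroxy-6-[(2-pentyl-1,3-dioxolan-2-yl)methyl]benzoic acid F13. The ketals are then hydrolysed in aqueous acetic acid/THF at 40 °C; no benzyl ester is left to be displaced, and any ring closure on the carboxyl is a reversible lactol equilibrium, so this should give 15.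

## Further compounds

F1 | step 7 | 7-(benzyloxy)-2,2-dimethyl-5-[(2-pentyl-1,3-dioxolan-2-yl)methyl]-4H-1,3-benzodioxin-4-one | CCCCCC1(Cc2cc(OCc3ccccc3)cc3OC(C)(C)OC(=O)c23)OCCO1
F2 | step 7 | 3-(benzyloxy)-6-(oxomethylidene)-5-[(2-pentyl-1,3-dioxolan-2-yl)methyl]cyclohexa-2,4-dien-1-one | O=C=C1C(=O)C=C(OCc2ccccc2)C=C1CC1(CCCCC)OCCO1
F3 | step 7 | benzyl 4-({4-(benzyloxy)-2-hydroxy-6-[(2-pentyl-1,3-dioxolan-2-yl)methyl]benzoyl}oxy)-2-hydroxy-6-[(2-pentyl-1,3-dioxolan-2-yl)methyl]benzoate | CCCCCC1(Cc2cc(OCc3ccccc3)cc(O)c2C(=O)Oc2cc(O)c(C(=O)OCc3ccccc3)c(CC3(CCCCC)OCCO3)c2)OCCO1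
F4 | step 7 | benzyl 4-{[4-(benzyloxy)-2-hydroxy-6-(2-oxoheptyl)benzoyl]oxy}-2-hydroxy-6-(2-oxoheptyl)benzoate | CCCCCC(=O)Cc1cc(OCc2ccccc2)cc(O)c1C(=O)Oc1cc(O)c(C(=O)OCc2ccccc2)c(CC(=O)CCCCC)c1
F5 | step 6 | benzyl 2,4-bis(benzyloxy)-6-[(2-pentyl-1,3-dioxolan-2-yl)methyl]benzoate | CCCCCC1(Cc2cc(OCc3ccccc3)cc(OCc3ccccc3)c2C(=O)OCc2ccccc2)OCCO1
F6 | step 6 | 2,4-bis(benzyloxy)-6-[(2-pentyl-1,3-dioxolan-2-yl)methyl]benzoic acid | CCCCCC1(Cc2cc(OCc3ccccc3)cc(OCc3ccccc3)c2C(=O)O)OCCO1
F7 | step 6 | benzyl 4-({2,4-bis(benzyloxy)-6-[(2-pentyl-1,3-dioxolan-2-yl)methyl]benzoyl}oxy)-2-hydroxy-6-[(2-pentyl-1,3-dioxolan-2-yl)methyl]benzoate | CCCCCC1(Cc2cc(OCc3ccccc3)cc(OCc3ccccc3)c2C(=O)Oc2cc(O)c(C(=O)OCc3ccccc3)c(CC3(CCCCC)OCCO3)c2)OCCO1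
F8 | step 6 | benzyl 4-{[2,4-bis(benzyloxy)-6-(2-oxoheptyl)benzoyl]oxy}-2-hydroxy-6-(2-oxoheptyl)benzoate | CCCCCC(=O)Cc1cc(OCc2ccccc2)cc(OCc2ccccc2)c1C(=O)Oc1cc(O)c(C(=O)OCc2ccccc2)c(CC(=O)CCCCC)c1
F9 | step 5 | benzyl 3,5,7-trioxo-8-(2-pentyl-1,3-dioxolan-2-yl)octanoate | CCCCCC1(CC(=O)CC(=O)CC(=O)CC(=O)OCc2ccccc2)OCCO1
F10 | step 5 | benzyl 2-hydroxy-4,6-dioxo-2-[(2-pentyl-1,3-dioxolan-2-yl)methyl]cyclohexane-1-carboxylate (stereoisomer mixture, both centres lost on aromatization) | CCCCCC1(CC2(O)CC(=O)CC(=O)C2C(=O)OCc2ccccc2)OCCO1
F11 | step 4 | 2-(2-pentyl-1,3-dioxolan-2-yl)acetaldehyde | CCCCCC1(CC=O)OCCO1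
F12 | step 4 | 6-[4-hydroxy-2-oxo-5-(2-pentyl-1,3-dioxolan-2-yl)pentyl]-2,2-dimethyl-4H-1,3-dioxin-4-one (racemic) | CCCCCC1(CC(O)CC(=O)CC2=CC(=O)OC(C)(C)O2)OCCO1
F13 | step 8 | 4-({2,4-dihydroxy-6-[(2-pentyl-1,3-dioxolan-2-yl)methyl]benzoyl}oxy)-2-hydroxy-6-[(2-pentyl-1,3-dioxolan-2-yl)methyl]benzoic acid | CCCCCC1(Cc2cc(O)cc(O)c2C(=O)Oc2cc(O)c(C(=O)O)c(CC3(CCCCC)OCCO3)c2)OCCO1
A1 | alternative 1 | 3,5-bis(methoxymethoxy)benzyne | COCOC1=CC(OCOC)=CC#C1
A2 | alternative 1 | dibenzyl malonate | O=C(CC(=O)OCc1ccccc1)OCc1ccccc1
A3 | alternative 1 | dibenzyl 3,5-bis(methoxymethoxy)homophthalate | COCOc1cc(OCOC)c(C(=O)OCc2ccccc2)c(CC(=O)OCc2ccccc2)c1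
A4 | alternative 2 | 2-{[3,5-bis(benzyloxy)-2-iodophenyl]methyl}-2-pentyl-1,3-dioxolane | CCCCCC1(Cc2cc(OCc3ccccc3)cc(OCc3ccccc3)c2I)OCCO1
A5 | alternative 2 | benzyl 2-(benzyloxy)-4-hydroxy-6-[(2-pentyl-1,3-dioxolan-2-yl)methyl]benzoate | CCCCCC1(Cc2cc(O)cc(OCc3ccccc3)c2C(=O)OCc2ccccc2)OCCO1
A6 | alternative 2 | carbon monoxide | [C-]#[O+]
A7 | alternative 2 | benzyl 2-(benzyloxy)-4-({2,4-bis(benzyloxy)-6-[(2-pentyl-1,3-dioxolan-2-yl)methyl]benzoyl}oxy)-6-[(2-pentyl-1,3-dioxolan-2-yl)methyl]benzoate | CCCCCC1(Cc2cc(OCc3ccccc3)cc(OCc3ccccc3)c2C(=O)Oc2cc(OCc3ccccc3)c(C(=O)OCc3ccccc3)c(CC3(CCCCC)OCCO3)c2)OCCO1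
A8 | alternative 3 | 1,1-dimethoxy-3-(trimethylsilyloxy)buta-1,3-diene | COC(OC)=CC(=C)O[Si](C)(C)C
A9 | alternative 3 | benzyl 4-(2-pentyl-1,3-dioxolan-2-yl)but-2-ynoate | CCCCCC1(CC#CC(=O)OCc2ccccc2)OCCO1
A10 | alternative 3 | benzyl 4-hydroxy-2-methoxy-6-[(2-pentyl-1,3-dioxolan-2-yl)methyl]benzoate | CCCCCC1(Cc2cc(O)cc(OC)c2C(=O)OCc2ccccc2)OCCO1
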